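The runs were generated by integration with made-up constants; the scatter is artificial.

Read 51.4% of the E charged as the plateau of L in the north-west flask, the mean of its last 3 readings.

| flask | E | Q | X | temperature | remark | time |
|---|---|---|---|---|---|---|
| north-west | 0.050 M | 2.1 µM | 9.8 µM | 25 °C | the very flask that is asked about, followed so far |  |
| north-east | 0.050 M | 2.1 µM | 20 µM | 20 °C | run made earlier |  |
| flask | 0.050 M | 2.1 µM | 9.8 µM | 25 °C |  | 8.0 d |

| run | time / d | L / % | E / % |
|---|---|---|---|
| north-west | 0.417 | 14.3 | 85.9 |
| north-west | 1.25 | 30.2 | 67.6 |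
| north-west | 2.50 | 44.6 | 58.3 |
| north-west | 3.00 | 45.7 | 52.1 |
| north-west | 5.00 | 50.9 | 49.0 |
| north-west | 6.00 | 52.2 | 49.7 |
| north-west | 8.00 | 51.2 | 48.0 |
| north-east | 2.00 | 29.1 | 71.6 |
| north-east | 4.00 | 45.2 | 56.1 |
| north-east | 6.00 | 48.0 | 49.7 |
| north-east | 8.00 | 51.8 | 48.7 |
| north-east | 10.0 | 51.6 | 48.1 |
| north-east | 12.0 | 54.9 | 45.6 |
| north-east | 15.0 | 54.0 | 46.2 |

(standard deviation of a reading: 1 percentage point)

1. L, in percent of the E first charged, at 8.0 d
2. which option adds most L ("none" when 2 percentage points or less is all one gets) (grey / blue / red / ochre / none)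
3. L present, with what was taken out counted in, in percent of the E first charged, after grey
4. L present, with what was taken out counted in, in percent of the E first charged, after blue

- grey: at 8.0 d take out 90% of the L then present, then wait 2.5 d
- blue: change nothing and wait 2.5 d more
- red: at 8.0 d raise the temperature by 10 K, then wait 2.5 d
- ochre: at 8.0 d add Q, 100% of the amount charged, then wait 2.5 d

- what is taken out of L is counted as made
- additions bring no volume worth counting

The asked flask is the north-west flask itself, so reckon from its own curve. Its E lost reappears as L within the scatter, so treat it as one first-order lag. The north-east run changes X and temperature together, so set it aside for the lag.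

At 1.25 d, the mean of L formed and E consumed is 31.3%. This gives 1.33 d, the settling time τ, in which the gap between L and its plateau shrinks by the factor e; the trade calls it the relaxation time.

At 8.0 d my reckoning leaves a gap of 0.13 percentage points, less than the margin of 2 points, so, taking the plateau for an equilibrium and not for a dead catalyst, expect neither blue nor ochre to pay. Red looks unpromising, though not proven so: the north-east run, at 20 °C and with 20 µM of X, last read 54.0%, above this plateau, and it differs in both settings.

For grey, take out 46.3%. The same share of what stays gives a new plateau of 27.6%, and the lag over 2.5 d brings the count to 70.5%. Commit to grey.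

The forecast also says grey, with 51.3% now, 70.5% after grey and 51.4% after blue, and states “I take the enzyme as alive”.

The flask gives 51.4% now, 69.3% after grey and 51.6% after blue. The best option is grey, with a gain of 18 points.

    Q → Z (k = 0.00210 h⁻¹, Ea = 181 kJ mol⁻¹)
    E + Q ⇌ G (K = 8.20 M⁻¹, k = 1.10 × 10⁶ M⁻¹ h⁻¹, Ea = 48.0 kJ mol⁻¹, ΔH = −18.0 kJ mol⁻¹)
    G ⇌ Q + L (K = 0.130 M, k = 1500 h⁻¹, Ea = 80.0 kJ mol⁻¹, ΔH = 3.00 kJ mol⁻¹)
    Q + X ⇌ D, settled at all times (K = 24000 M⁻¹, ΔH = 2.00 kJ mol⁻¹)
    (constants at 25 °C)

On this flask, the gap of 0.13 points stands beside the simulated gain of 0.14 points for blue. Carry τ to the neighbour, the same flask read at 50 h: the lag gives 40.7%, and that flask shows 40.8%.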